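The chain is attached to the cyclohexene by sp2–sp3 coupling of an enol triflate, which traces the ring to 2,2,6-trimethylcyclohexanone. That ketone is grown from a five-membered ring: Lewis-acid-mediated insertion of the CH(CH3) carbon of diazoethane between C=O and CH2 of 2,2-dimethylcyclopentanone. The step exploits the cyclohexene carbon that carries the chain: it lies between the C(CH3)2 carbon and the C(CH3)= carbon, so as a carbonyl it has a single enolisable neighbour. The peroxide comes last: Sharpless epoxide, perhydrolysis with inversion at C6, then 1,2-dioxane closure by peroxide-anion opening of a cis-β-lactone at C3.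

Key step: step 1

Remark on numbering: C1, C2, C3 and C6 denote the ester carbon, the propanoate α-carbon and the two oxygen-bearing dioxane carbons of the target.

Assumption: in step 14 O-trimethylsilylquinidine is taken as the alkaloid that delivers the (3S,4R)-lactone; if the sense of induction is the opposite, the pseudoenantiomeric O-trimethylsilylquinine is used instead.

Step 1
Reactants: 1 2,2-dimethylcyclopentan-1-one; 2 N-ethyl-N-nitrosourea
Product: 4 2,2,6-trimethylcyclohexan-1-one (racemic), via diazoethane 3 (not isolated)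
Conditions: 2, KOH (40% aq), Et2O, 0 °C, ethereal layer dried over KOH; then 1, Sc(OTf)3 (10 mol %), toluene, −78 → −20 °C
Reagents that add atoms: none
Why: Sc(OTf)3 activates the carbonyl of 1 for attack by the nucleophilic carbon of diazoethane, and the diazonium alkoxide then loses N2 with a 1,2-shift of a ring C–C bond onto the former diazo carbon, so that the CH(CH3) unit becomes a ring member. The closest known reaction type is the Lewis-acid-catalysed single-carbon homologation of cycloalkanones by alkyl diazomethanes (Tiffeneau–Demjanov type). No ring is closed: the existing five-membered carbocycle is enlarged to the six-membered ring by migration of its CH2 carbon. The one new stereocenter (the methyl-bearing carbon of 4) is formed racemic and is of no consequence, because step 2 turns it into an alkene carbon. The step needs migration of the CH2 carbon and not of the quaternary carbon, which the gem-dimethyl group should secure, since the less substituted, less hindered α-carbon migrates in these insertions. It also needs to stop after one insertion, which the product secures because its carbonyl is now flanked by two branched carbons.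

Step 2
Reactants: 4 2,2,6-trimethylcyclohexan-1-one
Product: 6 2,6,6-trimethylcyclohex-1-en-1-yl trifluoromethanesulfonate, via lithium enolate 5 (not isolated)
Conditions: LiN(iPr)2, THF, −78 °C; then PhNTf2, −78 °C → rt
Reagents that add atoms: N-phenylbis(trifluoromethanesulfonimide) O=S(=O)(N(c1ccccc1)S(=O)(=O)C(F)(F)F)C(F)(F)F
Why: Enol triflate formation: 4 has a single α-hydrogen, so LiN(iPr)2 should give one enolate, whose O-sulfonylation places the triflate on the future chain-bearing carbon and erases the racemic stereocenter.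

Step 3
Reactants: 7 geranyl acetate
Product: 8 (2E,6E)-8-hydroxy-3,7-dimethylocta-2,6-dien-1-yl acetate
Conditions: SeO2 (0.3 equiv), tBuOOH (3 equiv), salicylic acid (0.1 equiv), CH2Cl2, rt
Reagents that add atoms: selenium dioxide O=[Se]=O (oxygen carrier, catalytic); tert-butyl hydroperoxide CC(C)(C)OO (terminal oxygen source)
Why: Riley allylic oxidation (ene reaction, then [2,3]-sigmatropic shift) should hydroxylate the (E)-methyl group of the terminal trisubstituted alkene, the other alkene being deactivated by its allylic acetate; no stereocenter is formed.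

Step 4
Reactants: 8 (2E,6E)-8-hydroxy-3,7-dimethylocta-2,6-dien-1-yl acetate
Product: 9 (2E,6E)-3,7-dimethyl-8-oxoocta-2,6-dien-1-yl acetate
Conditions: MnO2 (excess), CH2Cl2, rt
Reagents that add atoms: none
Why: Selective MnO2 oxidation of the allylic alcohol should give the (E)-enal and leave the acetate alone.

Step 5
Reactants: 9 (2E,6E)-3,7-dimethyl-8-oxoocta-2,6-dien-1-yl acetate
Product: 10 (2E,6E)-3,7-dimethylnona-2,6,8-trien-1-yl acetate
Conditions: Ph3PCH3Br, n-BuLi, THF, 0 °C; then 9, −78 → 0 °C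
Reagents that add atoms: methyltriphenylphosphonium bromide C[P+](c1ccccc1)(c1ccccc1)c1ccccc1.[Br-]
Why: Wittig methylenation: the unstabilised ylide should add to the aldehyde far faster than to the acetate at low temperature, giving the terminal diene without touching the trisubstituted alkenes.

Step 6
Reactants: 10 (2E,6E)-3,7-dimethylnona-2,6,8-trien-1-yl acetate
Product: 11 (2E,6E)-3,7-dimethylnona-2,6,8-trien-1-ol
Conditions: K2CO3 (0.2 equiv), MeOH, 0 °C → rt
Reagents that add atoms: none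
Why: Base-catalysed transesterification with methanol should free the allylic alcohol that the next step needs as a directing group.

Step 7
Reactants: 11 (2E,6E)-3,7-dimethylnona-2,6,8-trien-1-ol
Product: 12 [(2R,3R)-3-methyl-3-[(3E)-4-methylhexa-3,5-dien-1-yl]oxiran-2-yl]methanol
Conditions: Ti(OiPr)4 (10 mol %), D-(−)-diethyl tartrate (12 mol %), tBuOOH, 4 Å molecular sieves, CH2Cl2, −20 °C
Reagents that add atoms: tert-butyl hydroperoxide CC(C)(C)OO
Why: Sharpless asymmetric epoxidation: only the alkene of the allylic alcohol is bound to the Ti(OiPr)4–tartrate catalyst, and D-(−)-diethyl tartrate should deliver oxygen to the face that gives the (2R,3R)-epoxide (reagent control), the diene staying untouched.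

Step 8
Reactants: 12 [(2R,3R)-3-methyl-3-[(3E)-4-methylhexa-3,5-dien-1-yl]oxiran-2-yl]methanol; 6 2,6,6-trimethylcyclohex-1-en-1-yl trifluoromethanesulfonate
Product: 14 [(2R,3R)-3-methyl-3-[(3E)-4-methyl-6-(2,6,6-trimethylcyclohex-1-en-1-yl)hex-3-en-1-yl]oxiran-2-yl]methanol, via alkylborane 13 (not isolated)
Conditions: 9-BBN (2.2 equiv), THF, 0 °C → rt; then 6, PdCl2(dppf) (5 mol %), AsPh3 (10 mol %), Cs2CO3, DMF/H2O, rt → 50 °C
Reagents that add atoms: none
Why: B-alkyl Suzuki–Miyaura coupling: 9-BBN should hydroborate only the monosubstituted diene terminus (anti-Markovnikov), and the primary alkylborane is then transferred to the hindered enol triflate at the PdCl2(dppf)-derived catalyst, which forms the bond to the cyclohexene carbon between C(CH3)2 and C(CH3)=; the epoxide stereocenters are not involved.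

Step 9
Reactants: 14 [(2R,3R)-3-methyl-3-[(3E)-4-methyl-6-(2,6,6-trimethylcyclohex-1-en-1-yl)hex-3-en-1-yl]oxiran-2-yl]methanol
Product: 15 (2R,3S,6E)-3-hydroperoxy-3,7-dimethyl-9-(2,6,6-trimethylcyclohex-1-en-1-yl)non-6-ene-1,2-diol
Conditions: H2O2 (anhydrous, in Et2O, 8 equiv), H3PMo12O40 (2 mol %), Et2O, 0 °C → rt
Reagents that add atoms: hydrogen peroxide OO
Why: H3PMo12O40-catalysed perhydrolysis of the epoxide: H2O2 should open the acid-activated oxirane at its tertiary carbon from the side opposite the oxygen (borderline SN2, inversion), so the (3R) epoxide carbon becomes the (3S) tertiary hydroperoxide, the future C6.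

Step 10
Reactants: 15 (2R,3S,6E)-3-hydroperoxy-3,7-dimethyl-9-(2,6,6-trimethylcyclohex-1-en-1-yl)non-6-ene-1,2-diol
Product: 16 (2R,3S,6E)-3-[(tert-butyldimethylsilyl)peroxy]-3,7-dimethyl-9-(2,6,6-trimethylcyclohex-1-en-1-yl)non-6-ene-1,2-diol
Conditions: TBSCl (1.05 equiv), Et3N (1.2 equiv), CH2Cl2, 0 °C
Reagents that add atoms: tert-butyldimethylsilyl chloride CC(C)(C)[Si](C)(C)Cl
Why: Chemoselective O-silylation: Et3N should ionise only the hydroperoxide (pKa near 12.5), whose α-nucleophilic anion takes up TBSCl, while the neutral hydroxyls need a nucleophilic catalyst to react.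

Step 11
Reactants: 16 (2R,3S,6E)-3-[(tert-butyldimethylsilyl)peroxy]-3,7-dimethyl-9-(2,6,6-trimethylcyclohex-1-en-1-yl)non-6-ene-1,2-diol
Product: 17 (2S,5E)-2-[(tert-butyldimethylsilyl)peroxy]-2,6-dimethyl-8-(2,6,6-trimethylcyclohex-1-en-1-yl)oct-5-enal
Conditions: NaIO4, THF/pH 7 buffer, 0 °C → rt
Reagents that add atoms: none
Why: Malaprade glycol cleavage should remove the carbinol carbon as formaldehyde and leave an aldehyde next to the quaternary peroxy carbon, which has no α-hydrogen and so cannot epimerise or eliminate.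

Step 12
Reactants: 17 (2S,5E)-2-[(tert-butyldimethylsilyl)peroxy]-2,6-dimethyl-8-(2,6,6-trimethylcyclohex-1-en-1-yl)oct-5-enal
Product: 18 (2E,4S,7E)-4-[(tert-butyldimethylsilyl)peroxy]-4,8-dimethyl-10-(2,6,6-trimethylcyclohex-1-en-1-yl)deca-2,7-dienal
Conditions: Ph3P=CHCHO (1.3 equiv), toluene, 60 °C
Reagents that add atoms: (triphenylphosphoranylidene)acetaldehyde O=CC=P(c1ccccc1)(c1ccccc1)c1ccccc1
Why: Wittig reaction of the stabilised formyl ylide should add two carbons as the (E)-enal under neutral conditions that the silyl peroxide tolerates.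

Step 13
Reactants: 18 (2E,4S,7E)-4-[(tert-butyldimethylsilyl)peroxy]-4,8-dimethyl-10-(2,6,6-trimethylcyclohex-1-en-1-yl)deca-2,7-dienal
Product: 19 (4S,7E)-4-[(tert-butyldimethylsilyl)peroxy]-4,8-dimethyl-10-(2,6,6-trimethylcyclohex-1-en-1-yl)dec-7-enal
Conditions: Hantzsch ester (1.2 equiv), Bn2NH2+ CF3CO2− (10 mol %), THF, rt
Reagents that add atoms: none
Why: Organocatalytic transfer hydrogenation: the iminium ion of the enal should accept hydride from the Hantzsch ester at its β-carbon, which reduces only the conjugated C=C and uses neither metal nor phosphine that could cleave the O–O bond.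

Step 14
Reactants: 19 (4S,7E)-4-[(tert-butyldimethylsilyl)peroxy]-4,8-dimethyl-10-(2,6,6-trimethylcyclohex-1-en-1-yl)dec-7-enal; 20 propanoyl chloride
Product: 22 (3S,4R)-4-[(3S,6E)-3-[(tert-butyldimethylsilyl)peroxy]-3,7-dimethyl-9-(2,6,6-trimethylcyclohex-1-en-1-yl)non-6-en-1-yl]-3-methyloxetan-2-one, via methylketene 21 (not isolated)
Conditions: 20 (2 equiv), O-trimethylsilylquinidine (10 mol %), LiClO4 (1 equiv), iPr2NEt (2.5 equiv), CH2Cl2/Et2O, −78 °C
Reagents that add atoms: none
Why: Catalytic asymmetric acyl halide–aldehyde cyclocondensation: the alkaloid-bound ammonium enolate of methylketene should add to the LiClO4-activated aldehyde through a closed chair transition state and ring-close to the cis-β-lactone, the alkaloid fixing both new stereocenters as (3S,4R) independently of the remote peroxide center (catalyst control).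

Step 15
Reactants: 22 (3S,4R)-4-[(3S,6E)-3-[(tert-butyldimethylsilyl)peroxy]-3,7-dimethyl-9-(2,6,6-trimethylcyclohex-1-en-1-yl)non-6-en-1-yl]-3-methyloxetan-2-one
Product: 25 methyl (2S)-2-[(3S,6S)-6-methyl-6-[(3E)-4-methyl-6-(2,6,6-trimethylcyclohex-1-en-1-yl)hex-3-en-1-yl]-1,2-dioxan-3-yl]propanoate, via cesium peroxide 23 (not isolated), via cesium carboxylate 24 (not isolated)
Conditions: CsF (1.2 equiv), 18-crown-6, DMF, −20 → 0 °C; then MeI (5 equiv), 0 °C → rt
Reagents that add atoms: iodomethane CI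
Why: Proposed new method: fluoride removes the silyl group and frees a peroxide anion that should attack the lactone C4 from the side opposite the ring oxygen in a 6-exo-tet SN2 opening (alkyl–oxygen cleavage, driven by release of four-ring strain, the acyl carbon being reachable only through an eight-membered ring), which closes the 1,2-dioxane with inversion at C3 and leaves C2 and C6 untouched, after which the liberated carboxylate is methylated by MeI; the closest known reaction types are the SN2 opening of 3,4-disubstituted β-lactones at C4 by azide, sulfonamide anions and cuprates with inversion, and the 6-exo alkylation of peroxide anions by sulfonates.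

Compound list
1 | 2,2-dimethylcyclopentan-1-one | CC1(C)CCCC1=O | starting material
2 | N-ethyl-N-nitrosourea | CCN(N=O)C(N)=O | starting material
3 | diazoethane | CC=[N+]=[N-] | intermediate
4 | 2,2,6-trimethylcyclohexan-1-one (racemic) | CC1CCCC(C)(C)C1=O | intermediate
5 | lithium 2,6,6-trimethylcyclohex-1-en-1-olate | CC1=C([O-])C(C)(C)CCC1.[Li+] | intermediate
6 | 2,6,6-trimethylcyclohex-1-en-1-yl trifluoromethanesulfonate | CC1=C(OS(=O)(=O)C(F)(F)F)C(C)(C)CCC1 | intermediate
7 | geranyl acetate, (2E)-3,7-dimethylocta-2,6-dien-1-yl acetate | CC(=O)OC/C=C(C)/CCC=C(C)C | starting material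
8 | (2E,6E)-8-hydroxy-3,7-dimethylocta-2,6-dien-1-yl acetate | CC(=O)OC/C=C(C)/CC/C=C(C)/CO | intermediate
9 | (2E,6E)-3,7-dimethyl-8-oxoocta-2,6-dien-1-yl acetate | CC(=O)OC/C=C(C)/CC/C=C(C)/C=O | intermediate
10 | (2E,6E)-3,7-dimethylnona-2,6,8-trien-1-yl acetate | CC(=O)OC/C=C(C)/CC/C=C(C)/C=C | intermediate
11 | (2E,6E)-3,7-dimethylnona-2,6,8-trien-1-ol | OC/C=C(C)/CC/C=C(C)/C=C | intermediate
12 | [(2R,3R)-3-methyl-3-[(3E)-4-methylhexa-3,5-dien-1-yl]oxiran-2-yl]methanol | C=C/C(C)=C/CC[C@@]1(C)O[C@@H]1CO | intermediate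
13 | 9-[(3E)-3-methyl-6-[(2R,3R)-2-methyl-3-[(9-borabicyclo[3.3.1]nonan-9-yloxy)methyl]oxiran-2-yl]hex-3-en-1-yl]-9-borabicyclo[3.3.1]nonane | B1(CC/C(C)=C/CC[C@@]2(C)O[C@@H]2COB3C4CCCC3CCC4)C5CCCC1CCC5 | intermediate
14 | [(2R,3R)-3-methyl-3-[(3E)-4-methyl-6-(2,6,6-trimethylcyclohex-1-en-1-yl)hex-3-en-1-yl]oxiran-2-yl]methanol | CC1=C(CC/C(C)=C/CC[C@@]2(C)O[C@@H]2CO)C(C)(C)CCC1 | intermediate
15 | (2R,3S,6E)-3-hydroperoxy-3,7-dimethyl-9-(2,6,6-trimethylcyclohex-1-en-1-yl)non-6-ene-1,2-diol | CC1=C(CC/C(C)=C/CC[C@](C)(OO)[C@H](O)CO)C(C)(C)CCC1 | intermediate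
16 | (2R,3S,6E)-3-[(tert-butyldimethylsilyl)peroxy]-3,7-dimethyl-9-(2,6,6-trimethylcyclohex-1-en-1-yl)non-6-ene-1,2-diol | CC1=C(CC/C(C)=C/CC[C@](C)(OO[Si](C)(C)C(C)(C)C)[C@H](O)CO)C(C)(C)CCC1 | intermediate
17 | (2S,5E)-2-[(tert-butyldimethylsilyl)peroxy]-2,6-dimethyl-8-(2,6,6-trimethylcyclohex-1-en-1-yl)oct-5-enal | CC1=C(CC/C(C)=C/CC[C@](C)(OO[Si](C)(C)C(C)(C)C)C=O)C(C)(C)CCC1 | intermediate
18 | (2E,4S,7E)-4-[(tert-butyldimethylsilyl)peroxy]-4,8-dimethyl-10-(2,6,6-trimethylcyclohex-1-en-1-yl)deca-2,7-dienal | CC1=C(CC/C(C)=C/CC[C@](C)(OO[Si](C)(C)C(C)(C)C)/C=C/C=O)C(C)(C)CCC1 | intermediate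
19 | (4S,7E)-4-[(tert-butyldimethylsilyl)peroxy]-4,8-dimethyl-10-(2,6,6-trimethylcyclohex-1-en-1-yl)dec-7-enal | CC1=C(CC/C(C)=C/CC[C@](C)(OO[Si](C)(C)C(C)(C)C)CCC=O)C(C)(C)CCC1 | intermediate
20 | propanoyl chloride | CCC(Cl)=O | starting material
21 | methylketene (prop-1-en-1-one) | CC=C=O | intermediate
22 | (3S,4R)-4-[(3S,6E)-3-[(tert-butyldimethylsilyl)peroxy]-3,7-dimethyl-9-(2,6,6-trimethylcyclohex-1-en-1-yl)non-6-en-1-yl]-3-methyloxetan-2-one | C[C@@H]1C(=O)O[C@@H]1CC[C@@](C)(OO[Si](C)(C)C(C)(C)C)CC/C=C(\C)CCC2=C(C)CCCC2(C)C | intermediate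
23 | cesium (3S,6E)-3,7-dimethyl-1-[(2R,3S)-3-methyl-4-oxooxetan-2-yl]-9-(2,6,6-trimethylcyclohex-1-en-1-yl)non-6-en-3-yl peroxide | C[C@@H]1C(=O)O[C@@H]1CC[C@@](C)(O[O-])CC/C=C(\C)CCC2=C(C)CCCC2(C)C.[Cs+] | intermediate
24 | cesium (2S)-2-[(3S,6S)-6-methyl-6-[(3E)-4-methyl-6-(2,6,6-trimethylcyclohex-1-en-1-yl)hex-3-en-1-yl]-1,2-dioxan-3-yl]propanoate | [O-]C(=O)[C@@H](C)[C@@H]1CC[C@](C)(CC/C=C(\C)CCC2=C(C)CCCC2(C)C)OO1.[Cs+] | intermediate
25 | methyl (2S)-2-[(3S,6S)-6-methyl-6-[(3E)-4-methyl-6-(2,6,6-trimethylcyclohex-1-en-1-yl)hex-3-en-1-yl]-1,2-dioxan-3-yl]propanoate | COC(=O)[C@@H](C)[C@@H]1CC[C@](C)(CC/C=C(\C)CCC2=C(C)CCCC2(C)C)OO1 | target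

Total step count: 15. Longest linear sequence: 13 steps (7 to 25, steps 3 to 15); the ring fragment (steps 1 and 2) joins at step 8.

Steps most likely to fail

1. Step 15 (Proposed new method). The peroxide anion or fluoride may act as a base and open the lactone by β-elimination to the 2-methyl enoate, which would then take up the peroxide by unselective conjugate addition. Attack at the lactone carbonyl by a second molecule, or base-induced Kornblum–DeLaMare fragmentation of the product at C3–H, may also compete. Fallback with known chemistry, from 22 back to 25: LiBH4 (THF, 0 °C) should reduce the lactone to the (2R,3R)-1,3-diol F1. TBSCl/imidazole should silylate the primary hydroxyl to give the silyl ether F2, and MsCl/Et3N should give the secondary mesylate F3. TBAF (THF, 0 °C) then removes the silyl groups, and the peroxide anion displaces the mesylate in a 6-exo SN2 closure with inversion at C3 (the established intramolecular alkylation of hydroperoxides) to give the dioxanyl propanol F4. TEMPO/PhI(OAc)2 followed by NaClO2 should give the dioxanyl propanoic acid F5, and TMSCHN2 (MeOH/toluene) gives 25.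

2. Step 9. The peroxo species formed from H3PMo12O40 and H2O2 may epoxidise the tetrasubstituted ring alkene or the trisubstituted chain alkene. The opening may also lose regiocontrol, or the β-hydroxy hydroperoxide may undergo acid-induced Hock-type cleavage. Fallback, from 14 back to 19: NaAlH2(OCH2CH2OMe)2 (THF, 0 °C) should open the epoxy alcohol at C2 to the (3R)-1,3-diol F6, with the tertiary C–O bond untouched. TsCl/pyridine gives the primary tosylate F7, and KOtBu closes the (2R)-oxetane F8. TMSOTf-catalysed opening with ethereal H2O2 at the tertiary carbon (inversion) should give the (3S)-hydroperoxy alcohol F9. TBSCl/Et3N gives the silyl peroxide alcohol F10, and Dess–Martin periodinane gives the silylperoxy aldehyde F11. Ph3P=CHOMe gives the methyl enol ether F12, and Hg(OAc)2 in aqueous THF followed by KI releases 19.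

3. Step 10. Silylation may also occur at the primary hydroxyl, giving mixtures of mono- and bis-silylated material that cannot be cleaved cleanly in step 11. Fallback, from 14 back to 16: Ac2O/pyridine should mask the primary hydroxyl as the epoxy acetate F13. Perhydrolysis as in step 9 gives the hydroperoxy hydroxy acetate F14. TBSCl/Et3N, now with only a hindered secondary hydroxyl as competitor, gives the silylperoxy hydroxy acetate F15, and iBu2AlH (CH2Cl2, −78 °C) removes the acetate to give 16.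

Further compounds
F1 | step 15 | (2R,3R,6S,9E)-6-[(tert-butyldimethylsilyl)peroxy]-2,6,10-trimethyl-12-(2,6,6-trimethylcyclohex-1-en-1-yl)dodec-9-ene-1,3-diol | C[C@H](CO)[C@H](O)CC[C@@](C)(OO[Si](C)(C)C(C)(C)C)CC/C=C(\C)CCC1=C(C)CCCC1(C)C
F2 | step 15 | (2R,3R,6S,9E)-1-[(tert-butyldimethylsilyl)oxy]-6-[(tert-butyldimethylsilyl)peroxy]-2,6,10-trimethyl-12-(2,6,6-trimethylcyclohex-1-en-1-yl)dodec-9-en-3-ol | C[C@H](CO[Si](C)(C)C(C)(C)C)[C@H](O)CC[C@@](C)(OO[Si](C)(C)C(C)(C)C)CC/C=C(\C)CCC1=C(C)CCCC1(C)C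
F3 | step 15 | (2R,3R,6S,9E)-1-[(tert-butyldimethylsilyl)oxy]-6-[(tert-butyldimethylsilyl)peroxy]-2,6,10-trimethyl-12-(2,6,6-trimethylcyclohex-1-en-1-yl)dodec-9-en-3-yl methanesulfonate | C[C@H](CO[Si](C)(C)C(C)(C)C)[C@H](OS(C)(=O)=O)CC[C@@](C)(OO[Si](C)(C)C(C)(C)C)CC/C=C(\C)CCC1=C(C)CCCC1(C)C
F4 | step 15 | (2R)-2-[(3S,6S)-6-methyl-6-[(3E)-4-methyl-6-(2,6,6-trimethylcyclohex-1-en-1-yl)hex-3-en-1-yl]-1,2-dioxan-3-yl]propan-1-ol | OC[C@@H](C)[C@@H]1CC[C@](C)(CC/C=C(\C)CCC2=C(C)CCCC2(C)C)OO1
F5 | step 15 | (2S)-2-[(3S,6S)-6-methyl-6-[(3E)-4-methyl-6-(2,6,6-trimethylcyclohex-1-en-1-yl)hex-3-en-1-yl]-1,2-dioxan-3-yl]propanoic acid | OC(=O)[C@@H](C)[C@@H]1CC[C@](C)(CC/C=C(\C)CCC2=C(C)CCCC2(C)C)OO1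
F6 | step 9 | (3R,6E)-3,7-dimethyl-9-(2,6,6-trimethylcyclohex-1-en-1-yl)non-6-ene-1,3-diol | CC1=C(CC/C(C)=C/CC[C@@](C)(O)CCO)C(C)(C)CCC1
F7 | step 9 | (3R,6E)-3-hydroxy-3,7-dimethyl-9-(2,6,6-trimethylcyclohex-1-en-1-yl)non-6-en-1-yl 4-methylbenzenesulfonate | CC1=C(CC/C(C)=C/CC[C@@](C)(O)CCOS(=O)(=O)c2ccc(C)cc2)C(C)(C)CCC1
F8 | step 9 | (2R)-2-methyl-2-[(3E)-4-methyl-6-(2,6,6-trimethylcyclohex-1-en-1-yl)hex-3-en-1-yl]oxetane | CC1=C(CC/C(C)=C/CC[C@@]2(C)OCC2)C(C)(C)CCC1
F9 | step 9 | (3S,6E)-3-hydroperoxy-3,7-dimethyl-9-(2,6,6-trimethylcyclohex-1-en-1-yl)non-6-en-1-ol | CC1=C(CC/C(C)=C/CC[C@](C)(OO)CCO)C(C)(C)CCC1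
F10 | step 9 | (3S,6E)-3-[(tert-butyldimethylsilyl)peroxy]-3,7-dimethyl-9-(2,6,6-trimethylcyclohex-1-en-1-yl)non-6-en-1-ol | CC1=C(CC/C(C)=C/CC[C@](C)(OO[Si](C)(C)C(C)(C)C)CCO)C(C)(C)CCC1
F11 | step 9 | (3S,6E)-3-[(tert-butyldimethylsilyl)peroxy]-3,7-dimethyl-9-(2,6,6-trimethylcyclohex-1-en-1-yl)non-6-enal | CC1=C(CC/C(C)=C/CC[C@](C)(OO[Si](C)(C)C(C)(C)C)CC=O)C(C)(C)CCC1
F12 | step 9 | tert-butyl[[(4S,7E)-1-methoxy-4,8-dimethyl-10-(2,6,6-trimethylcyclohex-1-en-1-yl)deca-1,7-dien-4-yl]peroxy]dimethylsilane (mixture of enol ether isomers) | CC1=C(CC/C(C)=C/CC[C@](C)(OO[Si](C)(C)C(C)(C)C)CC=COC)C(C)(C)CCC1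
F13 | step 10 | [(2R,3R)-3-methyl-3-[(3E)-4-methyl-6-(2,6,6-trimethylcyclohex-1-en-1-yl)hex-3-en-1-yl]oxiran-2-yl]methyl acetate | CC1=C(CC/C(C)=C/CC[C@@]2(C)O[C@@H]2COC(C)=O)C(C)(C)CCC1
F14 | step 10 | (2R,3S,6E)-3-hydroperoxy-2-hydroxy-3,7-dimethyl-9-(2,6,6-trimethylcyclohex-1-en-1-yl)non-6-en-1-yl acetate | CC1=C(CC/C(C)=C/CC[C@](C)(OO)[C@H](O)COC(C)=O)C(C)(C)CCC1
F15 | step 10 | (2R,3S,6E)-3-[(tert-butyldimethylsilyl)peroxy]-2-hydroxy-3,7-dimethyl-9-(2,6,6-trimethylcyclohex-1-en-1-yl)non-6-en-1-yl acetate | CC1=C(CC/C(C)=C/CC[C@](C)(OO[Si](C)(C)C(C)(C)C)[C@H](O)COC(C)=O)C(C)(C)CCC1
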